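## Structural features

The target is a 2,3-dihydrobenzofuran in which ring A (the benzo ring) is fused to a five-membered ring made of O1, C2, C3, C3a and C7a. C2 carries a 3,4,5-trimethoxyphenyl group, C3 a hydroxymethyl group, and C5 (para to O1) an (E)-3-hydroxyprop-1-enyl chain. C2 (R) and C3 (S) are adjacent and trans; both are benzylic, and C2 is also an aryl ether carbon. The fragile parts are the benzylic C2–O1 bond (ionisable by acid, cleaved by hydrogenolysis) and the cinnamyl alcohol (sensitive to acid, oxidants and hydrogenation), so the side chain is finished last. The pendant aryl ring has no free phenol, which rules out a biomimetic oxidative coupling. The real difficulty is the absolute configuration of the trans C2/C3 pair, which has no neighbouring group to direct a reagent. The feature used is the chain aryl–C2(O)–C3(ring A)–CH2–O: bonding the hydroxymethyl oxygen to C2 in place of O1 gives a 2,3-diaryl oxetane, the [2+2] adduct of an aromatic aldehyde C=O and a vinyl group on ring A. In that oxetane the ortho oxygen of ring A is placed for a five-membered closure onto C2 that expels the oxetane oxygen as the CH2OH group.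

## Logic of the disconnections

13 to 12: no skeletal bond is cut; the two C–H bonds of the allylic carbinol carbon are removed, so that carbon returns to the ester level. The enoate is robust and its E geometry is easy to secure. The forward step must reduce 1,2 only.

12 to 9 and 10 (through 11): the side-chain C=C bond is cut. This reduces the fragile three-carbon chain to a one-carbon substituent at C5 that can be carried through photochemistry and acid. The forward step must oxidise the benzylic alcohol of 9 in the presence of the aliphatic CH2OH and must give the E alkene.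

9 to 8: again no skeletal cut; the C5 carbinol returns to a methyl ester, the inert spectator form of this carbon. The hydride must leave the benzylic C2–O1 bond alone.

8 to 7: O1–C2 is cut and C2 is joined to the hydroxymethyl oxygen. The dihydrofuran becomes an oxetane whose strain drives the forward ring switch, and the C2 configuration follows from the oxetane by inversion while C3 is carried unchanged. The forward step must attack at C2 and not at C4, must proceed with inversion, and must select one enantiomer, because 7 is racemic.

7 to 6: the phenol O–H is exchanged for O–Si. The forward step must free the phenol without letting a phenoxide open the oxetane.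

6 to 4 and 5: C2–C3 and O–C4 are cut in a retro-[2+2] sense, which gives two simple arenes. The forward photocycloaddition must put oxygen on the terminal alkene carbon, close trans, and outcompete waste channels of the triplet aldehyde. The design of 4 serves this in four ways:
- the phenol is capped, so there is no O–H for the triplet to abstract;
- the alkene is terminal, so triplet energy transfer only wastes photons and causes no E/Z scrambling;
- the ester is meta to the vinyl group, so it does not extend the styrene chromophore into the irradiation window;
- the ortho silyloxy group adds bulk that favours trans closure.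

4 to 3 to 1 and 2: the O–Si bond and the aryl–vinyl bond are cut. The coupling must tolerate a free phenol and an ester.

## Other disconnections considered

Alternative 1: The cut is through C2–aryl and C3–CH2 on an intact benzofuran. 2-(1-Benzofuran-5-yl)-1,3-dioxolane A2 would be lithiated at C2 and combined with the aryl pinacol boronate A3. The ate complex would be allylated at C3 by a chiral π-allyl palladium electrophile (zerovalent palladium from Pd2(dba)3, BINAP) while the aryl group shifts from boron to C2, giving boronic ester A1.
- In its favour: two C–C bonds and both stereocentres form in one catalytic asymmetric step, and anti addition across C2=C3 puts the aryl group trans to the C3 substituent. On absolute stereocontrol this is better than the chosen plan, which resolves a racemate and gives up half of the material.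
- Against it here: the C3 substituent arrives as a three-carbon allyl group that must be isomerised, cleaved and reduced to CH2OH. The tertiary, benzylic, oxygen-bearing C2–B bond must be replaced by C–H with retention. The acetal must still be unmasked and homologated. The close analogues of the migration are on indoles, where dearomatisation costs less.
- Comparison: structurally the chosen plan is leaner, because the photocycloaddition forms only atoms of the target, while A1 carries two carbons and a boron that are removed again. Mechanistically the two are about equal, each having one step without a close analogue. In step count the alternative should be longer (about six operations after A1 against five after 6).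

Alternative 2: The cut is O1–C2 together with the bond from C3 to its one-carbon substituent, leading to the 2-hydroxystilbene A4. A divalent palladium catalyst, Pd(OCOCF3)2 with a chiral bis(oxazoline), under CO in methanol with a quinone reoxidant, would add the phenol oxygen to the aryl-bearing alkene carbon and carbonylate the C3–Pd bond to give diester A5. One hydride reduction of both esters would then give 13.
- In its favour: it is by far the shortest path (A4 should be reachable in about three steps, then two more). Every carbon and oxidation level of the target is in place after the key step, and enantiocontrol is catalytic. On step and atom economy it is clearly better than the chosen plan.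
- Against it here: the closure is 5-endo onto an internal stilbene. In the anti-oxypalladation mode that leads to the trans product, the palladium at C3 is syn to the hydrogen at C2, and loss of that hydrogen gives an aromatic 2-arylbenzofuran; CO insertion would have to outrun it. The trans/cis outcome depends on anti versus syn oxypalladation, and the enoate is a second alkene competing for the metal.
- Comparison: in structural fit it is equal or better. Mechanistically it is weaker: in the chosen plan each ring-forming event has a close known analogue and only the enantiomer selection is new, whereas here the ring-forming step itself is uncertain. In step count it is better.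

Alternative 3: The cut goes through ring A (C3a–C4 and C7a–C7), so the arene is built last on a dihydrofuran that already holds both stereocentres. The trans lactone A6 would be converted into its silyl ketene acetal A7, which would undergo inverse-demand [4+2] cycloaddition with methyl coumalate A8. Loss of CO2 and silanol would aromatise the adduct to ester A9.
- In its favour: the stereocentres are set by ground-state chemistry on a butyrolactone, where trans is thermodynamically preferred and no resolution is needed, so absolute control is better than in the chosen plan. The cascade is thermal, with regiochemistry fixed by polarity (nucleophilic ketene acetal carbon to C6 of A8), which puts the ester at C5. A9 is the silyl ether of 8, so the endgame is equal apart from one desilylation.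
- Against it here: enantiopure A6 needs several steps of its own. Aromatisation must expel silanol and not the ring oxygen, otherwise the dihydrofuran opens.
- Comparison: its key step is mechanistically at least as secure as a photocycloaddition with a built-in energy-wasting channel. Structurally it spends steps building a benzene ring that the chosen plan buys. In step count it should be longer (about eleven or twelve against eight).

Key step: step 3

Remark on the chemistry: 6 and 7 are racemic trans compounds whose names and SMILES show the (2S,3S) enantiomer that leads to 13, single-enantiomer material begins with 8, and because an invertive opening transfers the relative configuration of the oxetane (C2 inverts, C3 is untouched, so (2S,3S)-7 maps onto (2R,3S)-8 and a cis oxetane would give the cis dihydrobenzofuran), the minor cis oxetane is removed after step 3.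

## Route

Step 1
Reactants: 1 methyl 3-bromo-4-hydroxybenzoate; 2 potassium vinyltrifluoroborate
Product: 3 methyl 4-hydroxy-3-vinylbenzoate
Conditions: PdCl2(dppf)·CH2Cl2 (cat.), Cs2CO3, THF/H2O (9:1), 80 °C
Reagents that add atoms: none
Why: Suzuki–Miyaura coupling of an aryl bromide with a vinyltrifluoroborate; the phenol is carried as its phenoxide and the methyl ester is inert to carbonate here. Vinylation comes before silylation because an aryl silyl ether para to an ester would not survive hot aqueous base.

Step 2
Reactants: 3 methyl 4-hydroxy-3-vinylbenzoate
Product: 4 methyl 4-(tert-butyldimethylsilyloxy)-3-vinylbenzoate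
Conditions: TBSCl, imidazole, DMF, 23 °C
Reagents that add atoms: tert-butyldimethylsilyl chloride, CC(C)(C)[Si](C)(C)Cl
Why: Standard O-silylation of a phenol. The cap removes the phenolic O–H, which would reduce the triplet aldehyde of step 3 by hydrogen transfer, and it is later removed by fluoride without acid.

Step 3
Reactants: 4 methyl 4-(tert-butyldimethylsilyloxy)-3-vinylbenzoate; 5 3,4,5-trimethoxybenzaldehyde
Product: 6 methyl 4-(tert-butyldimethylsilyloxy)-3-[(2S,3S)-2-(3,4,5-trimethoxyphenyl)oxetan-3-yl]benzoate (racemic, trans)
Conditions: hν (350 nm lamps, Pyrex filter), 5 (3 equiv), degassed C6H6, 15 °C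
Reagents that add atoms: none
Why: Paternò–Büchi [2+2] photocycloaddition: light above 330 nm is absorbed only by 5, whose triplet n,π* state adds through oxygen to the terminal alkene carbon of 4 and gives a triplet 1,4-biradical with one radical on the ketyl carbon and one on the benzylic carbon of ring A. After intersystem crossing the two radical centres combine, so the oxetane closes stepwise, O–C4 first by radical addition and C2–C3 last by recombination of the 1,4-biradical. The closest known reaction type is the photocycloaddition of benzaldehyde to styrene-type alkenes, which gives 2,3-diaryl oxetanes with this regiochemistry. The step needs regioselectivity, and the substrate secures it because attack of oxygen on CH2 is the only mode that leaves a benzylic radical. C2 and C3 are set relative to each other in the closure of the freely rotating biradical, where the two aryl groups, one of them bearing the bulky ortho silyloxy group, should take the trans arrangement; the absolute configuration is not controlled and 6 forms as the racemate. Chemoselectivity rests on the silyl cap, since a free phenol would quench the triplet aldehyde, and on the terminal alkene, for which triplet energy transfer from 5 is only an energy-wasting channel without E/Z scrambling. The minor cis oxetane and the excess of 5 are removed by chromatography.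

Step 4
Reactants: 6 methyl 4-(tert-butyldimethylsilyloxy)-3-[(2S,3S)-2-(3,4,5-trimethoxyphenyl)oxetan-3-yl]benzoate (racemic)
Product: 7 methyl 4-hydroxy-3-[(2S,3S)-2-(3,4,5-trimethoxyphenyl)oxetan-3-yl]benzoate (racemic, trans)
Conditions: Bu4NF, AcOH (1:1), THF, 0 °C
Reagents that add atoms: none
Why: Fluoride cleavage of an aryl silyl ether; oxetane, ester and aryl methyl ethers are inert to fluoride. Acetic acid keeps the freed phenol protonated, because a phenoxide could open the oxetane without selection and preferentially at the unhindered C4; 7 is passed through base-washed silica and used at once.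

Step 5
Reactants: 7 methyl 4-hydroxy-3-[(2S,3S)-2-(3,4,5-trimethoxyphenyl)oxetan-3-yl]benzoate (racemic)
Product: 8 methyl (2R,3S)-3-(hydroxymethyl)-2-(3,4,5-trimethoxyphenyl)-2,3-dihydrobenzofuran-5-carboxylate
Conditions: TRIP [3,3′-bis(2,4,6-triisopropylphenyl)-1,1′-binaphthyl-2,2′-diyl hydrogen phosphate, the hand matched to (2S,3S)-7, 10 mol %], 4 Å molecular sieves, PhMe, −20 °C, stopped near half conversion
Reagents that add atoms: none
Why: Proposed new method: the phosphoric acid should bind 7 at two points, its P=O oxygen accepting the phenol O–H and its P–OH hydrogen-bonding to the oxetane oxygen, so that positive charge builds at the benzylic C2 (stabilised by the trimethoxyphenyl group) and the phenol oxygen attacks C2 anti to the departing oxygen in a 5-exo-tet closure with inversion, C3 being untouched and acid activation directing the attack to C2 and not to C4; the two enantiomers of 7 form diastereomeric contact pairs with the catalyst that should react at different rates, so that stopping near half conversion should give (2R,3S)-8 from (2S,3S)-7 and leave the (2R,3R) enantiomer of 7 unchanged; the closest known reaction types are the chiral-phosphoric-acid-catalysed desymmetrising intramolecular openings of 3-substituted oxetanes and the acid-promoted closure of ortho-(oxetan-3-yl)phenols to 3-(hydroxymethyl)dihydrobenzofurans.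

Step 6
Reactants: 8 methyl (2R,3S)-3-(hydroxymethyl)-2-(3,4,5-trimethoxyphenyl)-2,3-dihydrobenzofuran-5-carboxylate
Product: 9 [(2R,3S)-2-(3,4,5-trimethoxyphenyl)-2,3-dihydrobenzofuran-3,5-diyl]dimethanol
Conditions: LiAlH4, THF, 0 °C
Reagents that add atoms: none
Why: Hydride reduction of the aryl ester to the benzylic alcohol. The benzylic ether C2–O1 and the aryl methyl ethers are not attacked, and neither stereocentre is next to an acidifying group.

Step 7
Reactants: 9 [(2R,3S)-2-(3,4,5-trimethoxyphenyl)-2,3-dihydrobenzofuran-3,5-diyl]dimethanol; 10 methyl (triphenylphosphoranylidene)acetate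
Product: 12 methyl (E)-3-[(2R,3S)-3-(hydroxymethyl)-2-(3,4,5-trimethoxyphenyl)-2,3-dihydrobenzofuran-5-yl]prop-2-enoate, via 5-formyl dihydrobenzofuran 11 (not isolated)
Conditions: MnO2 (activated, excess), CH2Cl2, 40 °C
Reagents that add atoms: none
Why: Tandem oxidation–Wittig olefination: MnO2 oxidises the benzylic alcohol and leaves the unactivated aliphatic CH2OH, and aldehyde 11 is trapped as it forms by the stabilised ylide 10, which should give the E enoate. No stereocentre is formed or endangered.

Step 8
Reactants: 12 methyl (E)-3-[(2R,3S)-3-(hydroxymethyl)-2-(3,4,5-trimethoxyphenyl)-2,3-dihydrobenzofuran-5-yl]prop-2-enoate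
Product: 13 (E)-3-[(2R,3S)-3-(hydroxymethyl)-2-(3,4,5-trimethoxyphenyl)-2,3-dihydrobenzofuran-5-yl]prop-2-en-1-ol (CNP0077408.1)
Conditions: i-Bu2AlH (excess), CH2Cl2, −78 → 0 °C; aq. KNaC4H4O6
Reagents that add atoms: none
Why: 1,2-reduction of an α,β-unsaturated ester to the allylic alcohol by an aluminium hydride. The E alkene and both benzylic stereocentres are untouched.

## Compound list

1 | methyl 3-bromo-4-hydroxybenzoate | COC(=O)c1ccc(O)c(Br)c1 | starting material
2 | potassium vinyltrifluoroborate | C=C[B-](F)(F)F.[K+] | starting material
3 | methyl 4-hydroxy-3-vinylbenzoate | COC(=O)c1ccc(O)c(C=C)c1 | intermediate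
4 | methyl 4-(tert-butyldimethylsilyloxy)-3-vinylbenzoate | COC(=O)c1ccc(O[Si](C)(C)C(C)(C)C)c(C=C)c1 | intermediate
5 | 3,4,5-trimethoxybenzaldehyde | COc1cc(C=O)cc(OC)c1OC | starting material
6 | methyl 4-(tert-butyldimethylsilyloxy)-3-[(2S,3S)-2-(3,4,5-trimethoxyphenyl)oxetan-3-yl]benzoate (racemic trans; enantiomer carried on is drawn) | COc1cc([C@H]2OC[C@@H]2c2cc(C(=O)OC)ccc2O[Si](C)(C)C(C)(C)C)cc(OC)c1OC | intermediate
7 | methyl 4-hydroxy-3-[(2S,3S)-2-(3,4,5-trimethoxyphenyl)oxetan-3-yl]benzoate (racemic trans; enantiomer carried on is drawn) | COc1cc([C@H]2OC[C@@H]2c2cc(C(=O)OC)ccc2O)cc(OC)c1OC | intermediate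
8 | methyl (2R,3S)-3-(hydroxymethyl)-2-(3,4,5-trimethoxyphenyl)-2,3-dihydrobenzofuran-5-carboxylate | COc1cc([C@@H]2Oc3ccc(C(=O)OC)cc3[C@H]2CO)cc(OC)c1OC | intermediate
9 | [(2R,3S)-2-(3,4,5-trimethoxyphenyl)-2,3-dihydrobenzofuran-3,5-diyl]dimethanol | COc1cc([C@@H]2Oc3ccc(CO)cc3[C@H]2CO)cc(OC)c1OC | intermediate
10 | methyl (triphenylphosphoranylidene)acetate | COC(=O)C=P(c1ccccc1)(c1ccccc1)c1ccccc1 | starting material
11 | (2R,3S)-3-(hydroxymethyl)-2-(3,4,5-trimethoxyphenyl)-2,3-dihydrobenzofuran-5-carbaldehyde | COc1cc([C@@H]2Oc3ccc(C=O)cc3[C@H]2CO)cc(OC)c1OC | intermediate
12 | methyl (E)-3-[(2R,3S)-3-(hydroxymethyl)-2-(3,4,5-trimethoxyphenyl)-2,3-dihydrobenzofuran-5-yl]prop-2-enoate | COc1cc([C@@H]2Oc3ccc(/C=C/C(=O)OC)cc3[C@H]2CO)cc(OC)c1OC | intermediate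
13 | (E)-3-[(2R,3S)-3-(hydroxymethyl)-2-(3,4,5-trimethoxyphenyl)-2,3-dihydrobenzofuran-5-yl]prop-2-en-1-ol | COc1cc([C@@H]2Oc3ccc(/C=C/CO)cc3[C@H]2CO)cc(OC)c1OC | target

## Step count and least certain steps

Total step count: 8. Longest linear sequence: 8 steps (1 to 13); 2, 5 and 10 enter as purchased reagents.

Step 5 (Proposed new method). The most likely failure is insufficient discrimination between the two enantiomers of 7. A background opening catalysed by the fairly acidic para-ester phenol itself, or by traces of acid, would add unselective product, and loss of regiocontrol toward C4 is possible if any phenoxide is present. The fallback uses known chemistry, sets out from 7 and returns at 9. Catalytic TsOH·H2O in CH2Cl2 should open both enantiomers alike at C2 and give the racemic trans alcohol, that is 8 together with its enantiomer methyl (2S,3R)-3-(hydroxymethyl)-2-(3,4,5-trimethoxyphenyl)-2,3-dihydrobenzofuran-5-carboxylate F1. Acylation with (1S)-camphanic chloride (Et3N, DMAP, CH2Cl2) should give two diastereomeric esters, the (1S)-camphanate of 8 F2 and the (1S)-camphanate of the (2S,3R) alcohol F3, to be separated by chromatography or crystallisation. LiAlH4 in THF then cleaves the camphanate of F2 and reduces its methyl ester in one operation, which gives 9.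

Step 3 (key step). The likely failure is inefficient productive capture of the triplet aldehyde. Energy transfer to the styrene chromophore of 4 is exothermic, and the lowest triplet of a trimethoxy-substituted benzaldehyde may have enough π,π* character to slow attack on the alkene. Conversion could then stall while slow oligomerisation of 4 and photoreduction of 5 accumulate, and the trans preference in the biradical closure may be modest. The fallback replaces the photochemical two-bond construction by a polar one; it sets out from 4 (with 5) and returns at 8.
- Cross-metathesis of 4 with allylboronic acid pinacol ester (second-generation Grubbs catalyst, CH2Cl2, 40 °C) should give methyl 4-(tert-butyldimethylsilyloxy)-3-[(E)-3-(4,4,5,5-tetramethyl-1,3,2-dioxaborolan-2-yl)prop-1-enyl]benzoate F4.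
- Allylboration of 5 with F4 under a chiral phosphoric acid (a known mode for E γ-substituted allyl pinacolboronates and aromatic aldehydes), through a chair transition state, should give the anti homoallylic alcohol methyl 4-(tert-butyldimethylsilyloxy)-3-[(3R,4S)-4-hydroxy-4-(3,4,5-trimethoxyphenyl)but-1-en-3-yl]benzoate F5.
- Ozonolysis of the vinyl group with NaBH4 work-up should give methyl 4-(tert-butyldimethylsilyloxy)-3-[(1S,2S)-1,3-dihydroxy-1-(3,4,5-trimethoxyphenyl)propan-2-yl]benzoate F6.
- Bu4NF then frees methyl 3-[(1S,2S)-1,3-dihydroxy-1-(3,4,5-trimethoxyphenyl)propan-2-yl]-4-hydroxybenzoate F7.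
- BF3·OEt2 in CH2Cl2 should ionise the benzylic alcohol of F7, and the phenol should close trans to the C3 substituent, giving 8.

Step 4. The likely failure is premature, unselective ring opening: a phenoxide formed on desilylation can attack the oxetane, mainly at the unhindered C4, and the free phenol may also open on silica, so material would be lost before the chiral acid acts. The fallback changes how the phenol is masked; it sets out from 3 and returns at 7. Acetylation (Ac2O, pyridine) gives methyl 4-acetoxy-3-vinylbenzoate F8. Irradiation with 5 as in step 3 should give the racemic trans oxetane methyl 4-acetoxy-3-[(2S,3S)-2-(3,4,5-trimethoxyphenyl)oxetan-3-yl]benzoate F9. The aryl acetate is then cleaved near neutrality (NH4OAc, aqueous MeOH, 23 °C) to give 7 without fluoride or a naked phenoxide.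

Step 7. The likely failure is incomplete or unselective oxidation on the MnO2 surface in the presence of the ylide (variable oxidant activity, adsorption of the diol, slow attack on the aliphatic alcohol under forcing conditions). The fallback avoids any oxidation; it sets out from 8 and returns at 12. Treatment of 8 with MeNH(OMe)·HCl and i-PrMgCl (THF, −20 °C) should give (2R,3S)-3-(hydroxymethyl)-N-methoxy-N-methyl-2-(3,4,5-trimethoxyphenyl)-2,3-dihydrobenzofuran-5-carboxamide F10. Reduction with i-Bu2AlH (THF, −78 °C) stops at aldehyde 11, which is isolated and condensed with 10 (PhMe, 80 °C) to give 12.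

## Further compounds

F1 | step 5 | methyl (2S,3R)-3-(hydroxymethyl)-2-(3,4,5-trimethoxyphenyl)-2,3-dihydrobenzofuran-5-carboxylate | COc1cc([C@H]2Oc3ccc(C(=O)OC)cc3[C@@H]2CO)cc(OC)c1OC
F2 | step 5 | methyl (2R,3S)-3-({[(1S,4R)-4,7,7-trimethyl-3-oxo-2-oxabicyclo[2.2.1]heptane-1-carbonyl]oxy}methyl)-2-(3,4,5-trimethoxyphenyl)-2,3-dihydrobenzofuran-5-carboxylate | COc1cc([C@@H]2Oc3ccc(C(=O)OC)cc3[C@H]2COC(=O)[C@@]45CC[C@@](C)(C(=O)O4)C5(C)C)cc(OC)c1OC
F3 | step 5 | methyl (2S,3R)-3-({[(1S,4R)-4,7,7-trimethyl-3-oxo-2-oxabicyclo[2.2.1]heptane-1-carbonyl]oxy}methyl)-2-(3,4,5-trimethoxyphenyl)-2,3-dihydrobenzofuran-5-carboxylate | COc1cc([C@H]2Oc3ccc(C(=O)OC)cc3[C@@H]2COC(=O)[C@@]45CC[C@@](C)(C(=O)O4)C5(C)C)cc(OC)c1OC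
F4 | step 3 | methyl 4-(tert-butyldimethylsilyloxy)-3-[(E)-3-(4,4,5,5-tetramethyl-1,3,2-dioxaborolan-2-yl)prop-1-enyl]benzoate | COC(=O)c1ccc(O[Si](C)(C)C(C)(C)C)c(/C=C/CB2OC(C)(C)C(C)(C)O2)c1
F5 | step 3 | methyl 4-(tert-butyldimethylsilyloxy)-3-[(3R,4S)-4-hydroxy-4-(3,4,5-trimethoxyphenyl)but-1-en-3-yl]benzoate | COc1cc([C@@H](O)[C@H](C=C)c2cc(C(=O)OC)ccc2O[Si](C)(C)C(C)(C)C)cc(OC)c1OC
F6 | step 3 | methyl 4-(tert-butyldimethylsilyloxy)-3-[(1S,2S)-1,3-dihydroxy-1-(3,4,5-trimethoxyphenyl)propan-2-yl]benzoate | COc1cc([C@@H](O)[C@H](CO)c2cc(C(=O)OC)ccc2O[Si](C)(C)C(C)(C)C)cc(OC)c1OC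
F7 | step 3 | methyl 3-[(1S,2S)-1,3-dihydroxy-1-(3,4,5-trimethoxyphenyl)propan-2-yl]-4-hydroxybenzoate | COc1cc([C@@H](O)[C@H](CO)c2cc(C(=O)OC)ccc2O)cc(OC)c1OC
F8 | step 4 | methyl 4-acetoxy-3-vinylbenzoate | COC(=O)c1ccc(OC(C)=O)c(C=C)c1
F9 | step 4 | methyl 4-acetoxy-3-[(2S,3S)-2-(3,4,5-trimethoxyphenyl)oxetan-3-yl]benzoate (racemic trans) | COc1cc([C@H]2OC[C@@H]2c2cc(C(=O)OC)ccc2OC(C)=O)cc(OC)c1OC
F10 | step 7 | (2R,3S)-3-(hydroxymethyl)-N-methoxy-N-methyl-2-(3,4,5-trimethoxyphenyl)-2,3-dihydrobenzofuran-5-carboxamide | COc1cc([C@@H]2Oc3ccc(C(=O)N(C)OC)cc3[C@H]2CO)cc(OC)c1OC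
A1 | alternative 1 | 2-[(2R,3R)-3-allyl-5-(1,3-dioxolan-2-yl)-2-(3,4,5-trimethoxyphenyl)-2,3-dihydrobenzofuran-2-yl]-4,4,5,5-tetramethyl-1,3,2-dioxaborolane | COc1cc([C@]2(B3OC(C)(C)C(C)(C)O3)Oc3ccc(C4OCCO4)cc3[C@H]2CC=C)cc(OC)c1OC
A2 | alternative 1 | 2-(1-benzofuran-5-yl)-1,3-dioxolane | O1CCOC1c1ccc2occc2c1
A3 | alternative 1 | 4,4,5,5-tetramethyl-2-(3,4,5-trimethoxyphenyl)-1,3,2-dioxaborolane | COc1cc(B2OC(C)(C)C(C)(C)O2)cc(OC)c1OC
A4 | alternative 2 | methyl (E)-3-{4-hydroxy-3-[(E)-2-(3,4,5-trimethoxyphenyl)ethenyl]phenyl}prop-2-enoate | COC(=O)/C=C/c1ccc(O)c(/C=C/c2cc(OC)c(OC)c(OC)c2)c1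
A5 | alternative 2 | methyl (2R,3R)-5-[(E)-3-methoxy-3-oxoprop-1-enyl]-2-(3,4,5-trimethoxyphenyl)-2,3-dihydrobenzofuran-3-carboxylate | COc1cc([C@@H]2Oc3ccc(/C=C/C(=O)OC)cc3[C@H]2C(=O)OC)cc(OC)c1OC
A6 | alternative 3 | (4S,5R)-4-[(tert-butyldimethylsilyloxy)methyl]-5-(3,4,5-trimethoxyphenyl)oxolan-2-one | COc1cc([C@@H]2OC(=O)C[C@H]2CO[Si](C)(C)C(C)(C)C)cc(OC)c1OC
A7 | alternative 3 | tert-butyldimethyl{[(2R,3S)-2-(3,4,5-trimethoxyphenyl)-5-(trimethylsilyloxy)-2,3-dihydrofuran-3-yl]methoxy}silane | COc1cc([C@@H]2OC(O[Si](C)(C)C)=C[C@H]2CO[Si](C)(C)C(C)(C)C)cc(OC)c1OC
A8 | alternative 3 | methyl 2-oxo-2H-pyran-5-carboxylate (methyl coumalate) | COC(=O)C1=COC(=O)C=C1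
A9 | alternative 3 | methyl (2R,3S)-3-(tert-butyldimethylsilyloxymethyl)-2-(3,4,5-trimethoxyphenyl)-2,3-dihydrobenzofuran-5-carboxylate | COc1cc([C@@H]2Oc3ccc(C(=O)OC)cc3[C@H]2CO[Si](C)(C)C(C)(C)C)cc(OC)c1OC
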